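The route rests on opening the dihydropyran ring fused to ring B at its aryl ether bond, O-4'–C(CH3)2, and closing it last. The precursor 15 is the open pentahydroxyflavone carrying three C5 units: 1,1-dimethylallyl at C-8, prenyl at C-2' and prenyl at C-3'. One acid-catalysed Markovnikov hydroalkoxylation should tell them apart: only the C-3' prenyl has an ortho hydroxyl (O-4') to trap its tertiary cation in a six-membered ring; the C-2' prenyl has carbon neighbours only, and the ring A vinyl group could give only a secondary cation. Precursor 15 comes from a Claisen–Schmidt/Algar–Flynn–Oyamada union of two Claisen-derived fragments.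

Key step: step 11

Remark on the chemistry: ring B is numbered C-1' (bonded to C-2 of the chromenone), C-2' (prenyl), C-3', C-4' (ether oxygen), C-5' (OH), C-6' (H); the target has no stereocentre; 2-bromo-4,5-dihydroxybenzaldehyde is taken as purchasable.

Step 1
Reactants: 1 2,4,6-trihydroxyacetophenone
Product: 2 1-[2,6-dihydroxy-4-(3-methylbut-2-enyloxy)phenyl]ethanone
Conditions: prenyl bromide (1.05 equiv), K2CO3 (1.0 equiv), acetone, reflux
Reagents that add atoms: 1-bromo-3-methylbut-2-ene (prenyl bromide), CC(C)=CCBr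
Why: Williamson etherification; the 4-hydroxyl is the only one not hydrogen-bonded to the acetyl carbonyl and is the most acidic, so one equivalent of base should alkylate it selectively on oxygen.

Step 2
Reactants: 2 1-[2,6-dihydroxy-4-(3-methylbut-2-enyloxy)phenyl]ethanone
Product: 4 1-[2,4,6-trihydroxy-3-(2-methylbut-3-en-2-yl)phenyl]ethanone, via ortho-dienone 3 (not isolated)
Conditions: PhNEt2, 190 °C, Ar
Reagents that add atoms: none
Why: Aromatic Claisen rearrangement ([3,3]-sigmatropic shift with allylic inversion); the two ortho carbons of 2 are equivalent by symmetry, so a single dienone 3 should form and enolise to the one C-(1,1-dimethylallyl) phenol 4.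

Step 3
Reactants: 4 1-[2,4,6-trihydroxy-3-(2-methylbut-3-en-2-yl)phenyl]ethanone
Product: 5 1-[2-hydroxy-4,6-bis(methoxymethoxy)-3-(2-methylbut-3-en-2-yl)phenyl]ethanone
Conditions: MOMCl (2.2 equiv), i-Pr2NEt, CH2Cl2, 0 °C to rt
Reagents that add atoms: chloromethyl methyl ether (MOMCl), COCCl
Why: Phenol acetalisation (MOM protection); the unchelated 4-hydroxyl and the unhindered chelated 6-hydroxyl should react, while the hydroxyl wedged between the acetyl group and the quaternary carbon stays free and so becomes the pyranone oxygen next to C-8.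

Step 4
Reactants: 6 2-bromo-4,5-dihydroxybenzaldehyde
Product: 7 2-bromo-5-hydroxy-4-[(2-methylbut-3-en-2-yl)oxy]benzaldehyde
Conditions: tert-butyl 2-methylbut-3-en-2-yl carbonate (1.1 equiv), Pd(PPh3)4 (2 mol %), THF, 0 °C
Reagents that add atoms: tert-butyl 2-methylbut-3-en-2-yl carbonate, C=CC(C)(C)OC(=O)OC(C)(C)C
Why: Decarboxylative Tsuji–Trost O-allylation; the tert-butoxide set free deprotonates the more acidic 4-hydroxyl (para to the formyl group), whose phenoxide attacks the more substituted end of the (1,1-dimethylallyl)palladium complex under kinetic control at 0 °C, where the C–Br bond should not add to zerovalent palladium.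

Step 5
Reactants: 7 2-bromo-5-hydroxy-4-[(2-methylbut-3-en-2-yl)oxy]benzaldehyde
Product: 9 2-bromo-4,5-dihydroxy-3-(3-methylbut-2-enyl)benzaldehyde, via ortho-dienone 8 (not isolated)
Conditions: o-xylene, 140 °C, Ar
Reagents that add atoms: none
Why: Aromatic Claisen rearrangement; the tertiary allyl ether migrates with allylic inversion to C-3, the only free ortho carbon (the other carries the hydroxyl), and dienone 8 enolises to the linear 3-prenyl catechol.

Step 6
Reactants: 9 2-bromo-4,5-dihydroxy-3-(3-methylbut-2-enyl)benzaldehyde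
Product: 10 2-bromo-4,5-bis(methoxymethoxy)-3-(3-methylbut-2-enyl)benzaldehyde
Conditions: MOMCl (3 equiv), i-Pr2NEt, CH2Cl2, 0 °C to rt
Reagents that add atoms: chloromethyl methyl ether (MOMCl), COCCl
Why: Phenol acetalisation (MOM protection) masks the catechol against base and peroxide and keeps the 4-oxygen from adding to the neighbouring prenyl group before the last step.

Step 7
Reactants: 10 2-bromo-4,5-bis(methoxymethoxy)-3-(3-methylbut-2-enyl)benzaldehyde
Product: 11 4,5-bis(methoxymethoxy)-2,3-bis(3-methylbut-2-enyl)benzaldehyde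
Conditions: tributyl(prenyl)stannane (1.3 equiv), Pd(PPh3)4 (5 mol %), DMF, 90 °C
Reagents that add atoms: tributyl(3-methylbut-2-en-1-yl)stannane, CCCC[Sn](CCCC)(CCCC)CC=C(C)C
Why: Stille coupling; the ortho formyl group speeds oxidative addition of the hindered C–Br bond, and reductive elimination at the unsubstituted allyl terminus should give the linear prenyl arene.

Step 8
Reactants: 5 1-[2-hydroxy-4,6-bis(methoxymethoxy)-3-(2-methylbut-3-en-2-yl)phenyl]ethanone; 11 4,5-bis(methoxymethoxy)-2,3-bis(3-methylbut-2-enyl)benzaldehyde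
Product: 12 (E)-3-[4,5-bis(methoxymethoxy)-2,3-bis(3-methylbut-2-enyl)phenyl]-1-[2-hydroxy-4,6-bis(methoxymethoxy)-3-(2-methylbut-3-en-2-yl)phenyl]prop-2-en-1-one
Conditions: KOH (50% aq.), EtOH, rt
Reagents that add atoms: none
Why: Claisen–Schmidt condensation of the methyl ketone with the non-enolisable aldehyde; the E enone is the thermodynamic product.

Step 9
Reactants: 12 (E)-3-[4,5-bis(methoxymethoxy)-2,3-bis(3-methylbut-2-enyl)phenyl]-1-[2-hydroxy-4,6-bis(methoxymethoxy)-3-(2-methylbut-3-en-2-yl)phenyl]prop-2-en-1-one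
Product: 14 2-[4,5-bis(methoxymethoxy)-2,3-bis(3-methylbut-2-enyl)phenyl]-3-hydroxy-5,7-bis(methoxymethoxy)-8-(2-methylbut-3-en-2-yl)-4H-chromen-4-one, via trans-dihydroflavonol 13 (not isolated)
Conditions: 30% H2O2, NaOH (aq.), MeOH–THF, 0 °C to rt
Reagents that add atoms: hydrogen peroxide, OO
Why: Algar–Flynn–Oyamada oxidation; hydroperoxide attack on the enone and six-membered closure by the 2'-phenoxide should give the trans-dihydroflavonol 13, which alkaline peroxide dehydrogenates to the flavonol, while the isolated alkenes are inert to nucleophilic peroxide.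

Step 10
Reactants: 14 2-[4,5-bis(methoxymethoxy)-2,3-bis(3-methylbut-2-enyl)phenyl]-3-hydroxy-5,7-bis(methoxymethoxy)-8-(2-methylbut-3-en-2-yl)-4H-chromen-4-one
Product: 15 2-[4,5-dihydroxy-2,3-bis(3-methylbut-2-enyl)phenyl]-3,5,7-trihydroxy-8-(2-methylbut-3-en-2-yl)-4H-chromen-4-one
Conditions: HCl (1.25 M in MeOH), 40 °C
Reagents that add atoms: none
Why: Acid-catalysed acetal methanolysis (MOM removal) under conditions mild enough that prenyl and 1,1-dimethylallyl groups next to free phenols should survive.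

Step 11
Reactants: 15 2-[4,5-dihydroxy-2,3-bis(3-methylbut-2-enyl)phenyl]-3,5,7-trihydroxy-8-(2-methylbut-3-en-2-yl)-4H-chromen-4-one
Product: 16 Broussoflavonol E
Conditions: p-TsOH·H2O (10 mol %), PhMe–1,4-dioxane (4:1), 60 °C
Reagents that add atoms: none
Why: Brønsted-acid-catalysed intramolecular Markovnikov hydroalkoxylation: the C-3' prenyl alkene is protonated at its CH carbon, helped by the neighbouring O-4'–H, and the tertiary cation is captured by O-4' to give the O–C(CH3)2 bond. The closest known reaction type is the acid cyclisation of ortho-prenylphenols to 2,2-dimethylchromans, which is known to spare a second prenyl group that has no ortho hydroxyl. The single ring closes in a 6-endo-trig mode (cation capture in a six-membered ring) and no stereocentre is created. The step needs three selectivities: C-3' prenyl over C-2' prenyl, prenyl over the C-8 1,1-dimethylallyl group, and six-membered over five-membered ether. The substrate secures them: C-2' is flanked by C-1' and C-3' and has no oxygen within reach (O-3 would need an eight-membered ring), so its cation can only lose a proton again; the C-8 vinyl group would have to pass through a secondary cation; and attack at the CH carbon (5-exo) would leave the charge on a secondary centre. Catalytic acid in an aprotic, non-nucleophilic medium, stopped at full conversion of 15, should keep hydration and alkene migration of the C-2' prenyl down.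

Compound list
1 | 2,4,6-trihydroxyacetophenone | CC(=O)c1c(O)cc(O)cc1O | starting material
2 | 1-[2,6-dihydroxy-4-(3-methylbut-2-enyloxy)phenyl]ethanone | CC(=O)c1c(O)cc(OCC=C(C)C)cc1O | intermediate
3 | rac-4-acetyl-3,5-dihydroxy-6-(2-methylbut-3-en-2-yl)cyclohexa-2,4-dien-1-one (ortho-dienone) | CC(=O)C1=C(O)C(C(C)(C)C=C)C(=O)C=C1O | intermediate
4 | 1-[2,4,6-trihydroxy-3-(2-methylbut-3-en-2-yl)phenyl]ethanone | CC(=O)c1c(O)c(C(C)(C)C=C)c(O)cc1O | intermediate
5 | 1-[2-hydroxy-4,6-bis(methoxymethoxy)-3-(2-methylbut-3-en-2-yl)phenyl]ethanone | CC(=O)c1c(O)c(C(C)(C)C=C)c(OCOC)cc1OCOC | intermediate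
6 | 2-bromo-4,5-dihydroxybenzaldehyde | O=Cc1cc(O)c(O)cc1Br | starting material
7 | 2-bromo-5-hydroxy-4-[(2-methylbut-3-en-2-yl)oxy]benzaldehyde | O=Cc1cc(O)c(OC(C)(C)C=C)cc1Br | intermediate
8 | rac-2-bromo-5-hydroxy-3-(3-methylbut-2-enyl)-4-oxocyclohexa-1,5-diene-1-carbaldehyde (ortho-dienone) | O=CC1=C(Br)C(CC=C(C)C)C(=O)C(O)=C1 | intermediate
9 | 2-bromo-4,5-dihydroxy-3-(3-methylbut-2-enyl)benzaldehyde | O=Cc1cc(O)c(O)c(CC=C(C)C)c1Br | intermediate
10 | 2-bromo-4,5-bis(methoxymethoxy)-3-(3-methylbut-2-enyl)benzaldehyde | O=Cc1cc(OCOC)c(OCOC)c(CC=C(C)C)c1Br | intermediate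
11 | 4,5-bis(methoxymethoxy)-2,3-bis(3-methylbut-2-enyl)benzaldehyde | O=Cc1cc(OCOC)c(OCOC)c(CC=C(C)C)c1CC=C(C)C | intermediate
12 | (E)-3-[4,5-bis(methoxymethoxy)-2,3-bis(3-methylbut-2-enyl)phenyl]-1-[2-hydroxy-4,6-bis(methoxymethoxy)-3-(2-methylbut-3-en-2-yl)phenyl]prop-2-en-1-one | C=CC(C)(C)c1c(O)c(C(=O)/C=C/c2cc(OCOC)c(OCOC)c(CC=C(C)C)c2CC=C(C)C)c(OCOC)cc1OCOC | intermediate
13 | rac-(2R,3R)-2-[4,5-bis(methoxymethoxy)-2,3-bis(3-methylbut-2-enyl)phenyl]-3-hydroxy-5,7-bis(methoxymethoxy)-8-(2-methylbut-3-en-2-yl)chroman-4-one (trans-dihydroflavonol, one enantiomer drawn) | O=C1c2c(OCOC)cc(OCOC)c(C(C)(C)C=C)c2O[C@H](c2cc(OCOC)c(OCOC)c(CC=C(C)C)c2CC=C(C)C)[C@H]1O | intermediate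
14 | 2-[4,5-bis(methoxymethoxy)-2,3-bis(3-methylbut-2-enyl)phenyl]-3-hydroxy-5,7-bis(methoxymethoxy)-8-(2-methylbut-3-en-2-yl)-4H-chromen-4-one | C=CC(C)(C)c1c(OCOC)cc(OCOC)c2c(=O)c(O)c(-c3cc(OCOC)c(OCOC)c(CC=C(C)C)c3CC=C(C)C)oc12 | intermediate
15 | 2-[4,5-dihydroxy-2,3-bis(3-methylbut-2-enyl)phenyl]-3,5,7-trihydroxy-8-(2-methylbut-3-en-2-yl)-4H-chromen-4-one | C=CC(C)(C)c1c(O)cc(O)c2c(=O)c(O)c(-c3cc(O)c(O)c(CC=C(C)C)c3CC=C(C)C)oc12 | intermediate
16 | Broussoflavonol E, 3,5,7-trihydroxy-2-[8-hydroxy-2,2-dimethyl-5-(3-methylbut-2-enyl)-3,4-dihydro-2H-chromen-6-yl]-8-(2-methylbut-3-en-2-yl)-4H-chromen-4-one | C=CC(C)(C)c1c(O)cc(O)c2c(=O)c(O)c(-c3cc(O)c4c(c3CC=C(C)C)CCC(C)(C)O4)oc12 | target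

Total step count: 11. Longest linear sequence: 8 steps (steps 4 to 11, from 6); ring A ketone 5 takes 3 steps and joins at step 8.

Steps most likely to fail

1. Step 11 (key step). The acid may protonate the C-2' prenyl group long enough for the double bond to migrate or for adventitious water to add, and on prolonged exposure the 7-hydroxyl may add to the 1,1-dimethylallyl group. The fallback closes the same O–C bond before any other alkene is present. It sets out from 9, which is cyclised with catalytic p-TsOH·H2O in PhMe at 60 °C to 5-bromo-8-hydroxy-2,2-dimethyl-3,4-dihydro-2H-chromene-6-carbaldehyde F1. MOMCl and i-Pr2NEt should give 5-bromo-8-(methoxymethoxy)-2,2-dimethyl-3,4-dihydro-2H-chromene-6-carbaldehyde F2. Stille coupling with tributyl(prenyl)stannane and Pd(PPh3)4 should give 8-(methoxymethoxy)-2,2-dimethyl-5-(3-methylbut-2-enyl)-3,4-dihydro-2H-chromene-6-carbaldehyde F3. Claisen–Schmidt condensation with 5 should give the chroman-bearing chalcone F4, and Algar–Flynn–Oyamada oxidation should pass through the racemic trans-dihydroflavonol F5 to the tris-MOM flavonol F6. Methanolic HCl then removes the three acetals, and the fallback comes back to the route at 16.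

2. Step 9. The 2'-phenoxide may attack the α-carbon of the oxidised enone in a five-membered closure, which the 6'-alkoxy group and the ortho-substituted ring B both favour, diverting material into the benzofuranone (aurone) manifold. The fallback separates ring closure from oxidation. It sets out from 12, which is cyclised by oxa-Michael addition (NaOAc, EtOH, reflux) to the racemic flavanone F7. Its lithium enolate (LiN(SiMe3)2, THF, −78 °C) is hydroxylated at C-3 with 2-(phenylsulfonyl)-3-phenyloxaziridine to give 13, now isolated. Dehydrogenation of 13 with NaOH and H2O2 in MeOH brings the fallback back to the route at 14.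

3. Step 4. Zerovalent palladium may insert into the C–Br bond, re-ionise the tertiary ether so that it collapses to the linear prenyl ether, or allylate the 5-hydroxyl. The fallback builds the tertiary ether without an allylpalladium species. It sets out from 6, which is alkylated with 3-chloro-3-methylbut-1-yne (K2CO3, KI, CuI cat., acetone, 50 °C) to 2-bromo-5-hydroxy-4-[(2-methylbut-3-yn-2-yl)oxy]benzaldehyde F8. Semi-hydrogenation of the alkyne (H2, Pd/CaCO3 poisoned with Pb(OAc)2, quinoline, EtOAc) brings the fallback back to the route at 7.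

Further compounds
F1 | step 11 | 5-bromo-8-hydroxy-2,2-dimethyl-3,4-dihydro-2H-chromene-6-carbaldehyde | O=Cc1cc(O)c2OC(C)(C)CCc2c1Br
F2 | step 11 | 5-bromo-8-(methoxymethoxy)-2,2-dimethyl-3,4-dihydro-2H-chromene-6-carbaldehyde | O=Cc1cc(OCOC)c2OC(C)(C)CCc2c1Br
F3 | step 11 | 8-(methoxymethoxy)-2,2-dimethyl-5-(3-methylbut-2-enyl)-3,4-dihydro-2H-chromene-6-carbaldehyde | O=Cc1cc(OCOC)c2OC(C)(C)CCc2c1CC=C(C)C
F4 | step 11 | (E)-1-[2-hydroxy-4,6-bis(methoxymethoxy)-3-(2-methylbut-3-en-2-yl)phenyl]-3-[8-(methoxymethoxy)-2,2-dimethyl-5-(3-methylbut-2-enyl)-3,4-dihydro-2H-chromen-6-yl]prop-2-en-1-one | C=CC(C)(C)c1c(O)c(C(=O)/C=C/c2cc(OCOC)c3OC(C)(C)CCc3c2CC=C(C)C)c(OCOC)cc1OCOC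
F5 | step 11 | rac-(2R,3R)-3-hydroxy-5,7-bis(methoxymethoxy)-2-[8-(methoxymethoxy)-2,2-dimethyl-5-(3-methylbut-2-enyl)-3,4-dihydro-2H-chromen-6-yl]-8-(2-methylbut-3-en-2-yl)chroman-4-one (one enantiomer drawn) | O=C1c2c(OCOC)cc(OCOC)c(C(C)(C)C=C)c2O[C@H](c2cc(OCOC)c3OC(C)(C)CCc3c2CC=C(C)C)[C@H]1O
F6 | step 11 | 3-hydroxy-5,7-bis(methoxymethoxy)-2-[8-(methoxymethoxy)-2,2-dimethyl-5-(3-methylbut-2-enyl)-3,4-dihydro-2H-chromen-6-yl]-8-(2-methylbut-3-en-2-yl)-4H-chromen-4-one | C=CC(C)(C)c1c(OCOC)cc(OCOC)c2c(=O)c(O)c(-c3cc(OCOC)c4OC(C)(C)CCc4c3CC=C(C)C)oc12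
F7 | step 9 | rac-2-[4,5-bis(methoxymethoxy)-2,3-bis(3-methylbut-2-enyl)phenyl]-5,7-bis(methoxymethoxy)-8-(2-methylbut-3-en-2-yl)chroman-4-one | O=C1CC(c2cc(OCOC)c(OCOC)c(CC=C(C)C)c2CC=C(C)C)Oc2c1c(OCOC)cc(OCOC)c2C(C)(C)C=C
F8 | step 4 | 2-bromo-5-hydroxy-4-[(2-methylbut-3-yn-2-yl)oxy]benzaldehyde | O=Cc1cc(O)c(OC(C)(C)C#C)cc1Br
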